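## Synthetic plan

- Retrosynthesis: cut the two C6–prenyl bonds of the cyclohexadienone (which re-aromatises the ring to an acylphloroglucinol), then the C–CH3 bond of the tertiary carbinol, then the bond between the exocyclic CH2 and the cyclopentane CH together with a temporary O–C bond to the future carbinol carbon, and last the isopropenyl–ring bond.
- Enabling feature: the CH2 hangs on ring carbon C4, between the oxygen-bearing C3 and C5, so CH2=C4–C3=O is a reduced o-quinone methide. The three contiguous cyclopentane stereocentres C(OH)CH3, CH(CH2) and CH(isopropenyl) correspond to the carbonyl, alpha and beta carbons of cyclopent-2-enone, and the carbinol oxygen is cis to the CH2.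
- Forward: both carbocycles are bought (phloroglucinol, cyclopent-2-enone). Isopropenyl is added to the five-membered ring and the enolate is kept as a silyl enol ether. The acylated, aminomethylated phloroglucinol releases the quinone methide, which joins the two rings through a transient cis-fused dihydropyran ketal. The ketal is reopened, methyl is added to the freed ketone, and gem-diprenylation dearomatises the six-membered ring last.
- Stereochemistry: the isopropenyl carbon comes from a rhodium–(S)-BINAP conjugate addition, the CH2-bearing carbon from anti approach of the quinone methide (with alpha-epimerisation as a safeguard), and the carbinol carbon from methyl attack anti to the neighbouring arylmethyl group.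

Key step: step 4

Remark: the target is drawn as one enol tautomer of a cyclic β-triketone; its keto–enol and ring–chain tautomers are treated as the same compound.

Remark: the sense of induction in step 3 is taken from the accepted facial model for rhodium–BINAP conjugate additions to cyclic enones, under which (S)-BINAP should give the (S) centre; the antipodal ligand would be used if the sense proved opposite.

## Route

Step 1
Reactants: 1 phloroglucinol (benzene-1,3,5-triol); 2 isovaleryl chloride (3-methylbutanoyl chloride)
Product: 3 phlorisovalerophenone (3-methyl-1-(2,4,6-trihydroxyphenyl)butan-1-one)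
Conditions: AlCl3 (3.5 equiv), PhNO2–CH2Cl2, 0 → 45 °C; ice/aq. HCl
Reagents that add atoms: none
Why: Friedel–Crafts C-acylation of the strongly activated triol, in which the first acyl group, chelated by its two ortho hydroxyls, deactivates the ring so that mono-acylation is expected; no stereocentre is formed.

Step 2
Reactants: 3 phlorisovalerophenone; 4 N,N-dimethylmethyleneiminium iodide (Eschenmoser's salt)
Product: 5 1-{3-[(dimethylamino)methyl]-2,4,6-trihydroxyphenyl}-3-methylbutan-1-one
Conditions: 4 (1.0 equiv), MeCN, −20 → 0 °C; then aq. NaHCO3 to pH 8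
Reagents that add atoms: none
Why: Mannich aminomethylation of an electron-rich phenol by a preformed iminium salt, in which the two free ring carbons are equivalent and the first product, formed as its ammonium iodide, is deactivated towards a second substitution, so one equivalent of 4 at low temperature should give the mono-adduct; no stereocentre is formed.

Step 3
Reactants: 6 cyclopent-2-en-1-one; 7 isopropenylmagnesium bromide (prop-1-en-2-ylmagnesium bromide)
Product: 9 trimethyl{[(3S)-3-(prop-1-en-2-yl)cyclopent-1-en-1-yl]oxy}silane, via isopropenylzinc chloride 8 (not isolated)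
Conditions: 7 (1.5 equiv), ZnCl2 (1.5 equiv), THF, 0 °C; then 6, [RhCl((S)-BINAP)]2 (2.5 mol%), Me3SiCl (1.5 equiv), THF, 20 °C; pentane, filtration, distillation
Reagents that add atoms: chlorotrimethylsilane, C[Si](C)(C)Cl
Why: Rhodium-catalysed asymmetric 1,4-addition of an organozinc reagent in an aprotic medium (a Hayashi–Miyaura-type conjugate addition with silyl trapping), in which the alkenyl–rhodium–(S)-BINAP species inserts the enone on one enantioface to set C3 as (S) and the oxa-π-allyl rhodium intermediate is silylated by the chlorosilane, so the enol ether double bond is fixed between C1 and C2.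

Step 4
Reactants: 5 1-{3-[(dimethylamino)methyl]-2,4,6-trihydroxyphenyl}-3-methylbutan-1-one; 9 trimethyl{[(3S)-3-(prop-1-en-2-yl)cyclopent-1-en-1-yl]oxy}silane
Product: 12 cis-fused silyl ketal 1-[(1S,3aR,9aR)-6,8-dihydroxy-1-(prop-1-en-2-yl)-3a-(trimethylsilyloxy)-1,2,3,3a,9,9a-hexahydrocyclopenta[b]chromen-7-yl]-3-methylbutan-1-one, via benzylic trimethylammonium iodide 10 (not isolated), via o-quinone methide 11 (not isolated)
Conditions: MeI (1.05 equiv), CH2Cl2, 0 °C → rt; then 9 (2.5 equiv), 2,6-lutidine (1.2 equiv, added slowly), CH2Cl2, rt → 40 °C; cold aq. NaHCO3 wash, crude product used directly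
Reagents that add atoms: none
Why: N-methylation turns the dimethylamino group into a permanently activated leaving group, and gentle deprotonation of the flanking phenol by 2,6-lutidine then expels trimethylamine to give the acyl-substituted o-quinone methide 11, an electron-poor 1-oxadiene (O=C–C=CH2) that re-aromatises as it reacts. The closest known reaction type is the inverse-electron-demand hetero-Diels–Alder reaction of o-quinone methides released from quaternised phenolic Mannich bases with enol ethers and silyl enol ethers, which in its stepwise limit is a Mukaiyama–Michael addition followed by ketalisation. The nucleophilic C2 of 9 bonds to the CH2 terminus and the quinone methide oxygen bonds to the silyloxy carbon, so the one ring formed, the dihydropyran, closes in a [4+2] mode (in the stepwise limit a 6-exo-trig capture of the silyloxocarbenium ion by phenoxide oxygen); closure through either oxygen flanking the CH2-bearing carbon is acceptable because both ketals lead to the same ketone. The new CH centre C9a is set by approach of the oxadiene to the face of the enol ether anti to the isopropenyl group on the adjacent C3 of 9, and the ketal centre C3a follows from suprafacial addition across the ring double bond, which enforces the cis ring fusion. The step needs chemoselectivity for the enol ether over the isopropenyl alkene and CH2-to-C2 regiochemistry, both secured by the polarisation and high nucleophilicity of the silyl enol ether; it also needs the quinone methide to be intercepted before it alkylates the free aromatic CH of another phloroglucinol, which is addressed by keeping the phenols un-ionised with a weak base, releasing 11 slowly and using 9 in excess.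

Step 5
Reactants: 12 cis-fused silyl ketal
Product: 14 (2R,3S)-3-(prop-1-en-2-yl)-2-[2,4,6-trihydroxy-3-(3-methylbutanoyl)benzyl]cyclopentan-1-one, via cyclic hemiketal 13 (not isolated)
Conditions: K2CO3 (3 equiv), MeOH, 0 °C → rt; then 1 M HCl to pH 4
Reagents that add atoms: none
Why: Base-catalysed methanolysis of the trimethylsilyl ketal gives hemiketal 13, which opens to the ketone because the acyl-stabilised phenoxide is a good leaving group, and under the same carbonate conditions the enolisable C2 equilibrates to the more stable trans-2,3-disubstituted cyclopentanone while the non-enolisable C3 is untouched.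

Step 6
Reactants: 14 (2R,3S)-3-(prop-1-en-2-yl)-2-[2,4,6-trihydroxy-3-(3-methylbutanoyl)benzyl]cyclopentan-1-one; 15 methylmagnesium bromide
Product: 16 1-(2,4,6-trihydroxy-3-{[(1R,2S,5S)-2-hydroxy-2-methyl-5-(prop-1-en-2-yl)cyclopentyl]methyl}phenyl)-3-methylbutan-1-one
Conditions: CeCl3 (anhydrous, 3 equiv), 15 (6 equiv), THF, −78 → 0 °C; aq. NH4Cl
Reagents that add atoms: none
Why: Organocerium-mediated 1,2-addition of a methyl Grignard reagent to an enolisable ketone, in which the first three equivalents convert the phenols into phenoxides that mask the doubly ortho-chelated aryl ketone as a vinylogous carboxylate and pull the hemiketal open, and methyl attacks the cyclopentanone face anti to the adjacent arylmethyl group, which places the new hydroxyl cis to the CH2 substituent and so sets the carbinol carbon as (S).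

Step 7
Reactants: 16 1-(2,4,6-trihydroxy-3-{[(1R,2S,5S)-2-hydroxy-2-methyl-5-(prop-1-en-2-yl)cyclopentyl]methyl}phenyl)-3-methylbutan-1-one; 17 prenyl bromide (1-bromo-3-methylbut-2-ene)
Product: 19 3,5-dihydroxy-4-{[(1R,2S,5S)-2-hydroxy-2-methyl-5-(prop-1-en-2-yl)cyclopentyl]methyl}-6,6-bis(3-methylbut-2-en-1-yl)-2-(3-methylbutanoyl)cyclohexa-2,4-dien-1-one, via monoprenyl intermediate 18 (not isolated)
Conditions: 17 (2.2 equiv), KOH (10% aq., 3 equiv), 0 °C, N2; then dilute HCl to pH 3
Reagents that add atoms: none
Why: Double SN2 C-alkylation of an ambident acylphloroglucinol phenoxide in water, as in the classical lupulone synthesis, in which hydrogen bonding to oxygen favours attack through carbon, the first prenyl group enters at the only unsubstituted ring carbon to give 18, the second enters at the same, less shielded carbon and dearomatises the ring to the weakly nucleophilic β-triketone enolate, and no stereocentre is formed because the two new groups are identical.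

## Compound list

1 | phloroglucinol (benzene-1,3,5-triol) | Oc1cc(O)cc(O)c1 | starting material
2 | isovaleryl chloride (3-methylbutanoyl chloride) | CC(C)CC(=O)Cl | starting material
3 | phlorisovalerophenone, 3-methyl-1-(2,4,6-trihydroxyphenyl)butan-1-one | CC(C)CC(=O)c1c(O)cc(O)cc1O | intermediate
4 | N,N-dimethylmethyleneiminium iodide (Eschenmoser's salt) | C=[N+](C)C.[I-] | starting material
5 | 1-{3-[(dimethylamino)methyl]-2,4,6-trihydroxyphenyl}-3-methylbutan-1-one | CC(C)CC(=O)c1c(O)cc(O)c(CN(C)C)c1O | intermediate
6 | cyclopent-2-en-1-one | O=C1C=CCC1 | starting material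
7 | isopropenylmagnesium bromide | C=C(C)[Mg]Br | starting material
8 | isopropenylzinc chloride | C=C(C)[Zn]Cl | intermediate
9 | trimethyl{[(3S)-3-(prop-1-en-2-yl)cyclopent-1-en-1-yl]oxy}silane | C=C(C)[C@H]1CCC(O[Si](C)(C)C)=C1 | intermediate
10 | N,N,N-trimethyl-1-[2,4,6-trihydroxy-3-(3-methylbutanoyl)phenyl]methanaminium iodide | CC(C)CC(=O)c1c(O)cc(O)c(C[N+](C)(C)C)c1O.[I-] | intermediate
11 | 3,5-dihydroxy-4-(3-methylbutanoyl)-6-methylidenecyclohexa-2,4-dien-1-one (o-quinone methide) | C=C1C(=O)C=C(O)C(C(=O)CC(C)C)=C1O | intermediate
12 | 1-[(1S,3aR,9aR)-6,8-dihydroxy-1-(prop-1-en-2-yl)-3a-(trimethylsilyloxy)-1,2,3,3a,9,9a-hexahydrocyclopenta[b]chromen-7-yl]-3-methylbutan-1-one (cis-fused; ring oxygen and benzylic CH2 on one face, isopropenyl on the other) | C=C(C)[C@H]1CC[C@]2(O[Si](C)(C)C)Oc3cc(O)c(C(=O)CC(C)C)c(O)c3C[C@H]12 | intermediate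
13 | 1-[(1S,3aS,9aR)-3a,6,8-trihydroxy-1-(prop-1-en-2-yl)-1,2,3,3a,9,9a-hexahydrocyclopenta[b]chromen-7-yl]-3-methylbutan-1-one (cyclic hemiketal) | C=C(C)[C@H]1CC[C@]2(O)Oc3cc(O)c(C(=O)CC(C)C)c(O)c3C[C@H]12 | intermediate
14 | (2R,3S)-3-(prop-1-en-2-yl)-2-[2,4,6-trihydroxy-3-(3-methylbutanoyl)benzyl]cyclopentan-1-one (trans) | C=C(C)[C@H]1CCC(=O)[C@@H]1Cc1c(O)cc(O)c(C(=O)CC(C)C)c1O | intermediate
15 | methylmagnesium bromide | C[Mg]Br | starting material
16 | 1-(2,4,6-trihydroxy-3-{[(1R,2S,5S)-2-hydroxy-2-methyl-5-(prop-1-en-2-yl)cyclopentyl]methyl}phenyl)-3-methylbutan-1-one (OH cis to CH2, isopropenyl trans to CH2) | C=C(C)[C@H]1CC[C@](C)(O)[C@@H]1Cc1c(O)cc(O)c(C(=O)CC(C)C)c1O | intermediate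
17 | prenyl bromide (1-bromo-3-methylbut-2-ene) | CC(C)=CCBr | starting material
18 | 1-(2,4,6-trihydroxy-3-{[(1R,2S,5S)-2-hydroxy-2-methyl-5-(prop-1-en-2-yl)cyclopentyl]methyl}-5-(3-methylbut-2-en-1-yl)phenyl)-3-methylbutan-1-one | C=C(C)[C@H]1CC[C@](C)(O)[C@@H]1Cc1c(O)c(CC=C(C)C)c(O)c(C(=O)CC(C)C)c1O | intermediate
19 | 3,5-dihydroxy-4-{[(1R,2S,5S)-2-hydroxy-2-methyl-5-(prop-1-en-2-yl)cyclopentyl]methyl}-6,6-bis(3-methylbut-2-en-1-yl)-2-(3-methylbutanoyl)cyclohexa-2,4-dien-1-one | C=C(C)[C@H]1CC[C@](C)(O)[C@@H]1CC1=C(O)C(CC=C(C)C)(CC=C(C)C)C(=O)C(C(=O)CC(C)C)=C1O | target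

## Step count

Total steps: 7. Longest linear sequence: 6 steps (steps 1, 2, 4, 5, 6 and 7, from phloroglucinol); the cyclopentenone branch (step 3) joins at step 4.

## Steps most likely to fail and fallbacks

**Step 4 (key step).** The quinone methide may C-alkylate the free aromatic CH of a second phloroglucinol unit (self-condensation) faster than it is captured by the enol ether. The acidic phenols may also protodesilylate the enol ether before it reacts. The fallback reverses the polarity of the union and sets out from 9 and 3.
- Enol ether 9 is aminomethylated at C2 with 4 (CH2Cl2, rt; Mannich reaction of a silyl enol ether, again anti to the isopropenyl group) to give (2S,3S)-2-[(dimethylamino)methyl]-3-(prop-1-en-2-yl)cyclopentan-1-one F1.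
- N-methylation with MeI and elimination with NaHCO3 give (3R)-2-methylidene-3-(prop-1-en-2-yl)cyclopentan-1-one F2. The spatial arrangement at C3 is that of 9; only the descriptor changes. F2 is generated in the presence of an excess of 3 and NaHCO3 in aqueous THF.
- The phenoxide ring carbon of 3 adds to the exocyclic enone in a Michael reaction, so the high C-nucleophilicity of the phloroglucinol becomes the productive pathway; the excess of 3 limits double alkylation.
- Carbonate equilibration as in step 5 secures the trans isomer, and the sequence comes back to the route at 14.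

**Step 7.** The dearomatising second alkylation may occur at the ring carbon that carries the cyclopentylmethyl group, the phenoxide may be O-prenylated, and alkylation may stop short or go too far. The fallback replaces the alkyl halide SN2 reaction by Tsuji–Trost allylation followed by olefin cross-metathesis and sets out from 16.
- Pd(PPh3)4 (zerovalent palladium) and allyl methyl carbonate (2.2 equiv) in THF at rt should give 4-{[(1R,2S,5S)-2-hydroxy-2-methyl-5-(prop-1-en-2-yl)cyclopentyl]methyl}-3,5-dihydroxy-2-(3-methylbutanoyl)-6,6-di(prop-2-en-1-yl)cyclohexa-2,4-dien-1-one F3. O-Allylation is reversible under palladium, and the bulky π-allyl electrophile is more sensitive to the shielding of the substituted ring carbon.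
- Double cross-metathesis with 2-methylbut-2-ene and the second-generation Grubbs catalyst RuCl2(=CHPh)(PCy3)(H2IMes) in CH2Cl2 at 40 °C turns both allyl groups into prenyl groups; the 1,1-disubstituted isopropenyl group should be inert. The sequence comes back to the route at 19.

**Step 6.** Facial selectivity may be poor, because the isopropenyl group lies on the face the methyl group must use. The magnesium and cerium polyphenoxide may be poorly soluble and convert incompletely, and enolisation may compete with addition. The fallback masks the phenols and sets out from 14.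
- TBSCl (3.6 equiv) and imidazole in DMF at rt → 40 °C give the tris-silyl ether (2R,3S)-2-[2,4,6-tris(tert-butyldimethylsilyloxy)-3-(3-methylbutanoyl)benzyl]-3-(prop-1-en-2-yl)cyclopentan-1-one F4.
- This neutral, soluble ketone carries a bulkier C2 substituent and can be treated at −78 °C with MeMgBr/CeCl3 or MeTi(OiPr)3 in THF to give the carbinol 1-(2,4,6-tris(tert-butyldimethylsilyloxy)-3-{[(1R,2S,5S)-2-hydroxy-2-methyl-5-(prop-1-en-2-yl)cyclopentyl]methyl}phenyl)-3-methylbutan-1-one F5.
- Bu4NF with AcOH in THF at 0 °C removes the three aryl silyl ethers, and the sequence comes back to the route at 16.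

## Further compounds

F1 | step 4 | (2S,3S)-2-[(dimethylamino)methyl]-3-(prop-1-en-2-yl)cyclopentan-1-one | C=C(C)[C@H]1CCC(=O)[C@@H]1CN(C)C
F2 | step 4 | (3R)-2-methylidene-3-(prop-1-en-2-yl)cyclopentan-1-one | C=C(C)[C@H]1CCC(=O)C1=C
F3 | step 7 | 4-{[(1R,2S,5S)-2-hydroxy-2-methyl-5-(prop-1-en-2-yl)cyclopentyl]methyl}-3,5-dihydroxy-2-(3-methylbutanoyl)-6,6-di(prop-2-en-1-yl)cyclohexa-2,4-dien-1-one | C=C(C)[C@H]1CC[C@](C)(O)[C@@H]1CC1=C(O)C(CC=C)(CC=C)C(=O)C(C(=O)CC(C)C)=C1O
F4 | step 6 | (2R,3S)-2-[2,4,6-tris(tert-butyldimethylsilyloxy)-3-(3-methylbutanoyl)benzyl]-3-(prop-1-en-2-yl)cyclopentan-1-one | C=C(C)[C@H]1CCC(=O)[C@@H]1Cc1c(O[Si](C)(C)C(C)(C)C)cc(O[Si](C)(C)C(C)(C)C)c(C(=O)CC(C)C)c1O[Si](C)(C)C(C)(C)C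
F5 | step 6 | 1-(2,4,6-tris(tert-butyldimethylsilyloxy)-3-{[(1R,2S,5S)-2-hydroxy-2-methyl-5-(prop-1-en-2-yl)cyclopentyl]methyl}phenyl)-3-methylbutan-1-one | C=C(C)[C@H]1CC[C@](C)(O)[C@@H]1Cc1c(O[Si](C)(C)C(C)(C)C)cc(O[Si](C)(C)C(C)(C)C)c(C(=O)CC(C)C)c1O[Si](C)(C)C(C)(C)C
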